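The route rests on disconnecting the C7–C1 bond between the carbinol carbon and ring A (the 3,4,5-trimethoxyphenyl ring). In one operation, addition of the ring A Grignard reagent to an (S)-2-aryloxypropanal forges this bond and sets C7; no ring is formed. The step exploits the 1,2-relationship of the C7 carbonyl oxygen to the ether oxygen O8 and the neighbouring ortho-methoxy oxygen on ring B, which together clamp magnesium so that the C8 methyl shields one aldehyde face, giving the threo (7S,8S) carbinol. The precursor aldehyde, with the methyl ester already in place, comes in three steps from methyl vanillate and (R)-1-(benzyloxy)propan-2-ol by Mitsunobu inversion, hydrogenolysis and oxidation.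

Key step: step 5

Remark: neolignan numbering is used (ring A = 3,4,5-trimethoxyphenyl, C7 = carbinol carbon, C8 = ether-bearing carbon, C9 = its methyl, O8 = ether oxygen, ring B = the methyl 3-methoxybenzoate ring). It is assumed that the Mitsunobu coupling inverts completely, so that alcohol 2 of high enantiomeric purity fixes C8 as S.

Step 1
Reactants: 1 methyl 4-hydroxy-3-methoxybenzoate (methyl vanillate); 2 (R)-1-(benzyloxy)propan-2-ol
Product: 3 methyl 4-{[(2S)-1-(benzyloxy)propan-2-yl]oxy}-3-methoxybenzoate
Conditions: PPh3, DIAD, THF, 0 °C → rt
Reagents that add atoms: none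
Why: Mitsunobu etherification of the acidic phenol proceeds by SN2 displacement of the alkoxyphosphonium ion of the unhindered secondary alcohol, so the 2R carbinol should be inverted to the 8S aryl ether while the neutral conditions leave the methyl ester and benzyl ether untouched.

Step 2
Reactants: 3 methyl 4-{[(2S)-1-(benzyloxy)propan-2-yl]oxy}-3-methoxybenzoate
Product: 4 methyl 4-{[(2S)-1-hydroxypropan-2-yl]oxy}-3-methoxybenzoate
Conditions: H2 (1 atm), 10% Pd/C, MeOH, rt
Reagents that add atoms: none
Why: Catalytic hydrogenolysis cleaves only the benzylic C–O bond of the benzyl ether, whereas the aryl alkyl ether at C8, the aryl methyl ethers and the ester are inert and C8 is not touched.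

Step 3
Reactants: 5 5-bromo-1,2,3-trimethoxybenzene
Product: 6 3,4,5-trimethoxyphenylmagnesium bromide (titrated THF solution, prepared ahead and used as such)
Conditions: Mg turnings, I2 (cat.), THF, 50 °C
Reagents that add atoms: magnesium, [Mg]
Why: Grignard formation by insertion of magnesium into the aryl C–Br bond is routine for this electron-rich bromide, and the methyl ethers are spectators.

Step 4
Reactants: 4 methyl 4-{[(2S)-1-hydroxypropan-2-yl]oxy}-3-methoxybenzoate
Product: 7 methyl 3-methoxy-4-{[(2S)-1-oxopropan-2-yl]oxy}benzoate
Conditions: Dess–Martin periodinane (1.2 equiv), CH2Cl2, 0 °C → rt; cold aq. Na2S2O3/NaHCO3 wash; used crude at once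
Reagents that add atoms: none
Why: Dess–Martin oxidation takes the primary alcohol to the aldehyde without base and without over-oxidation, conditions under which α-heteroatom-substituted stereocentres normally survive, so C8 should remain S.

Step 5
Reactants: 7 methyl 3-methoxy-4-{[(2S)-1-oxopropan-2-yl]oxy}benzoate; 6 3,4,5-trimethoxyphenylmagnesium bromide
Product: 9 methyl 4-{[(1S,2S)-1-hydroxy-1-(3,4,5-trimethoxyphenyl)propan-2-yl]oxy}-3-methoxybenzoate (target), via bromomagnesium C7-alkoxide 8 (not isolated)
Conditions: 7, MgBr2·OEt2 (2 equiv), CH2Cl2, −78 °C, 20 min; then 6 (1.2 equiv, concentrated THF solution) added slowly, −78 °C; sat. aq. NH4Cl, −78 °C → rt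
Reagents that add atoms: none
Why: MgBr2 binds the aldehyde oxygen, O8 and the ortho-methoxy oxygen of ring B, holding the C8–O8 bond syn-coplanar with C7=O in a five-membered chelate, and the aryl group of 6 then adds to the carbonyl carbon to form the C7–C1 bond and alkoxide 8, which is protonated on work-up. The closest known reaction type is the Cram-chelate addition of Grignard reagents to α-alkoxy aldehydes (1,2-asymmetric induction). No ring is closed. The new C7 stereocentre is controlled by the existing C8 centre: within the chelate the aryl group approaches the face carrying the C8 hydrogen, away from the C9 methyl, which for the 8S aldehyde should give the 7S (threo) carbinol. The step needs chelate over Felkin–Anh facial selectivity, aldehyde over methyl ester chemoselectivity and an intact C8; these are secured by the two ether donors flanking the carbonyl, excess MgBr2 in weakly coordinating CH2Cl2, and the far faster addition of an aryl Grignard reagent to an aldehyde than to a benzoate at −78 °C with a fresh aldehyde.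

Compound list
1 | methyl 4-hydroxy-3-methoxybenzoate (methyl vanillate) | COC(=O)c1ccc(O)c(OC)c1 | starting material
2 | (R)-1-(benzyloxy)propan-2-ol | C[C@@H](O)COCc1ccccc1 | starting material
3 | methyl 4-{[(2S)-1-(benzyloxy)propan-2-yl]oxy}-3-methoxybenzoate | COC(=O)c1ccc(O[C@@H](C)COCc2ccccc2)c(OC)c1 | intermediate
4 | methyl 4-{[(2S)-1-hydroxypropan-2-yl]oxy}-3-methoxybenzoate | COC(=O)c1ccc(O[C@@H](C)CO)c(OC)c1 | intermediate
5 | 5-bromo-1,2,3-trimethoxybenzene | COc1cc(Br)cc(OC)c1OC | starting material
6 | 3,4,5-trimethoxyphenylmagnesium bromide | COc1cc([Mg]Br)cc(OC)c1OC | intermediate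
7 | methyl 3-methoxy-4-{[(2S)-1-oxopropan-2-yl]oxy}benzoate | COC(=O)c1ccc(O[C@@H](C)C=O)c(OC)c1 | intermediate
8 | bromomagnesium (1S,2S)-2-[2-methoxy-4-(methoxycarbonyl)phenoxy]-1-(3,4,5-trimethoxyphenyl)propan-1-olate | COC(=O)c1ccc(O[C@@H](C)[C@@H](O[Mg]Br)c2cc(OC)c(OC)c(OC)c2)c(OC)c1 | intermediate
9 | methyl 4-{[(1S,2S)-1-hydroxy-1-(3,4,5-trimethoxyphenyl)propan-2-yl]oxy}-3-methoxybenzoate, (7S,8S) | COC(=O)c1ccc(O[C@@H](C)[C@@H](O)c2cc(OC)c(OC)c(OC)c2)c(OC)c1 | target

Total step count: 5. Longest linear sequence: 4 steps (steps 1, 2, 4 and 5); step 3 is the one-step side branch.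

Steps most likely to fail

Step 5. Facial selectivity may erode: O8 is a weak donor because its ring carries the para ester, and THF from the Grignard solution can strip magnesium from the chelate, so the Felkin–Anh pathway would deliver the 7R (erythro) epimer alongside 9. The fallback sets out from 9 as obtained in admixture with its 7R epimer and returns at 9. The mixture is oxidised at C7 with Dess–Martin periodinane in CH2Cl2 to the single ketone methyl 3-methoxy-4-{[(2S)-1-oxo-1-(3,4,5-trimethoxyphenyl)propan-2-yl]oxy}benzoate F1. F1 is then reduced with LiBH(s-Bu)3 in THF at −78 °C. A bulky, non-chelating hydride should attack under Felkin–Anh control with O8 anti to the incoming hydride; because hydride rather than aryl is now delivered, this mode leads to the threo alcohol 9. The C7 configuration is thus set by hydride delivery to a ketone instead of aryl delivery to an aldehyde.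

Step 4. C8 may lose configuration by enolisation of the α-aryloxy aldehyde in the presence of the acetic acid released or during aqueous work-up, and the aldehyde may hydrate. The fallback sets out from 1 and returns at 7 without an oxidation next to C8. Mitsunobu coupling of 1 with (R)-but-3-en-2-ol (PPh3, DIAD, THF, 0 °C) should give, with inversion, methyl 4-{[(2S)-but-3-en-2-yl]oxy}-3-methoxybenzoate F2. Ozonolysis of the terminal alkene (O3, CH2Cl2, −78 °C, stopped at the first excess of ozone) leads through the ozonide methyl 3-methoxy-4-{[(1S)-1-(1,2,4-trioxolan-3-yl)ethyl]oxy}benzoate F3, and reduction with PPh3 releases 7 under neutral, anhydrous conditions. The cold CH2Cl2 solution can be taken directly into step 5.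

Step 1. The redox condensation may stall with the ortho-substituted phenol and the secondary alcohol, or the activated alcohol may be consumed by elimination or by alkylation of the hydrazide by-product. The fallback sets out from 2 and returns at 3. Alcohol 2 is converted with MsCl and Et3N in CH2Cl2 at 0 °C into (R)-1-(benzyloxy)propan-2-yl methanesulfonate F4, which is isolated. F4 is then displaced by the phenoxide of 1 (Cs2CO3, DMF, 60 °C) in a Williamson SN2 reaction, again with inversion at C8, to give 3.

Further compounds
F1 | step 5 | methyl 3-methoxy-4-{[(2S)-1-oxo-1-(3,4,5-trimethoxyphenyl)propan-2-yl]oxy}benzoate | COC(=O)c1ccc(O[C@@H](C)C(=O)c2cc(OC)c(OC)c(OC)c2)c(OC)c1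
F2 | step 4 | methyl 4-{[(2S)-but-3-en-2-yl]oxy}-3-methoxybenzoate | COC(=O)c1ccc(O[C@@H](C)C=C)c(OC)c1
F3 | step 4 | methyl 3-methoxy-4-{[(1S)-1-(1,2,4-trioxolan-3-yl)ethyl]oxy}benzoate (ozonide, both configurations at the trioxolane carbon) | COC(=O)c1ccc(O[C@@H](C)C2OCOO2)c(OC)c1
F4 | step 1 | (R)-1-(benzyloxy)propan-2-yl methanesulfonate | C[C@@H](OS(C)(=O)=O)COCc1ccccc1
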